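**Plan**

1. Last cuts: the five benzyl ethers; then the C2–H and C3–H bonds of unit 1 (the 2-(4-hydroxyphenyl)chromanone) back to a flavone C2=C3; then the C2–aryl bond of unit 2 (the 8-linked 2-(4-methoxyphenyl)chromanone) back to a chromone and 4-methoxyphenylboronic acid.
2. Core cut: in the pyranone of unit 1 the bonds O1–C8a and C3–C4 are cut together, giving a deoxybenzoin enolate (O1–C2–C3 as a C,O-dinucleophile) and 2,4-bis(benzyloxy)-6-fluorobenzoyl chloride (C4 and C8a as a 1,3-dielectrophile).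
3. Enabling feature: C3 of unit 1 lies between C2 (a ketone carbon in the precursor) and aromatic C8 of unit 2, so its C–H is the only acidic one; in ring A the acyl carbon C4 sits ortho to the oxygen-bearing C8a and both other ring oxygens are meta to C8a, so an ortho fluorine is displaced once C4 is a ketone.
4. Forward order: chromone ring of unit 2 (from an iodinated 2'-hydroxyacetophenone), then the C8–CH2 bond by Pd ketone α-arylation, then the flavone ring of unit 1 (key step), then the chromanone of unit 2 (aryl addition), then the chromanone of unit 1 (hydrogenation), then debenzylation.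
5. Stereochemistry: C2 of unit 2 (S) from a ligand-controlled Pd-catalysed conjugate arylation; C2 of unit 1 (R) from a ligand-controlled hydrogenation; C3 of unit 1 (S) by equilibration to the trans-diequatorial isomer.
6. Helpers: fluorine (leaves in the key step); the chromone/flavone oxidation level (no stereocentre and no base-labile chromanone during the key step; removed in steps 9 and 10); benzyl ethers (removed in step 11).

Key step: step 8

Assumption: the sense of induction of the chiral ligands in steps 9 and 10 is assigned by analogy and the antipodal ligand is used if a first run shows the opposite sense; 14 and 16 have a hindered C3–C8 axis between the units and are carried as atropisomer mixtures that converge once C3 becomes sp3.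

**Step 1**
Reactants: 1 1-[2,4-bis(benzyloxy)-6-hydroxyphenyl]ethan-1-one
Product: 2 1-[4,6-bis(benzyloxy)-2-hydroxy-3-iodophenyl]ethan-1-one
Conditions: NIS (1.05 equiv), CF3CO2H (cat.), MeCN, 0 °C to rt
Reagents that add atoms: N-iodosuccinimide, O=C1CCC(=O)N1I
Why: Electrophilic aromatic iodination, expected at the less hindered ring position ortho to the chelated phenol (C3) rather than between the two benzyloxy groups, which later fixes the linkage at C8 of unit 2.

**Step 2**
Reactants: 2 1-[4,6-bis(benzyloxy)-2-hydroxy-3-iodophenyl]ethan-1-one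
Product: 4 5,7-bis(benzyloxy)-8-iodo-4H-chromen-4-one, via enaminone 3 (not isolated)
Conditions: Me2NCH(OMe)2, toluene, 100 °C; then conc. HCl, CH2Cl2, rt
Reagents that add atoms: N,N-dimethylformamide dimethyl acetal, COC(OC)N(C)C
Why: Enaminone formation followed by acid-mediated addition–elimination of the only free phenol (loss of Me2NH) is the standard chromone annulation of 2'-hydroxyacetophenones and places iodine at C8.

**Step 3**
Reactants: 4 5,7-bis(benzyloxy)-8-iodo-4H-chromen-4-one; 5 1-[4-(benzyloxy)phenyl]ethan-1-one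
Product: 6 5,7-bis(benzyloxy)-8-{2-[4-(benzyloxy)phenyl]-2-oxoethyl}-4H-chromen-4-one
Conditions: Pd2(dba)3 (2.5 mol%), XPhos (6 mol%), K3PO4 (2.5 equiv), toluene, 90 °C
Reagents that add atoms: none
Why: Palladium-catalysed ketone α-arylation (Buchwald–Hartwig type) with a bulky biaryl phosphine suited to di-ortho-substituted electron-rich aryl iodides; the weak base keeps the enolate concentration low so the chromone should be spared, and the crowded product should resist a second arylation.

**Step 4**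
Reactants: 7 5-fluorobenzene-1,3-diol
Product: 8 1,3-bis(benzyloxy)-5-fluorobenzene
Conditions: BnBr (2.2 equiv), K2CO3, DMF, 60 °C
Reagents that add atoms: benzyl bromide, BrCc1ccccc1
Why: Williamson etherification of both phenols.

**Step 5**
Reactants: 8 1,3-bis(benzyloxy)-5-fluorobenzene
Product: 10 2,4-bis(benzyloxy)-6-fluorobenzaldehyde, via iminium salt 9 (not isolated)
Conditions: POCl3, DMF, 0 to 70 °C; then aq. NaOAc
Reagents that add atoms: N,N-dimethylformamide, CN(C)C=O; water, O
Why: Vilsmeier–Haack formylation, expected at the position flanked by fluorine and one benzyloxy group (ortho/para to both ethers) rather than the more hindered position between the two benzyloxy groups.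

**Step 6**
Reactants: 10 2,4-bis(benzyloxy)-6-fluorobenzaldehyde
Product: 11 2,4-bis(benzyloxy)-6-fluorobenzoic acid
Conditions: NaClO2, NaH2PO4, 2-methyl-2-butene, t-BuOH/H2O, rt
Reagents that add atoms: sodium chlorite, [Na+].[O-]Cl=O
Why: Pinnick oxidation, with the alkene scavenger trapping HOCl so that the electron-rich ring is not chlorinated.

**Step 7**
Reactants: 11 2,4-bis(benzyloxy)-6-fluorobenzoic acid
Product: 12 2,4-bis(benzyloxy)-6-fluorobenzoyl chloride
Conditions: (COCl)2, DMF (cat.), CH2Cl2, 0 °C to rt; used crude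
Reagents that add atoms: oxalyl chloride, O=C(Cl)C(=O)Cl
Why: Acid chloride formation through the catalytic chloroiminium species; benzyl ethers and the aryl fluoride are inert.

**Step 8**
Reactants: 6 5,7-bis(benzyloxy)-8-{2-[4-(benzyloxy)phenyl]-2-oxoethyl}-4H-chromen-4-one; 12 2,4-bis(benzyloxy)-6-fluorobenzoyl chloride
Product: 14 5,7-bis(benzyloxy)-3-[5,7-bis(benzyloxy)-4-oxo-4H-chromen-8-yl]-2-[4-(benzyloxy)phenyl]-4H-chromen-4-one, via beta-diketone 13 (not isolated)
Conditions: LiN(SiMe3)2 (2.2 equiv), toluene/THF, −78 °C; 12, −78 to 0 °C; then DMF, 90 °C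
Reagents that add atoms: none
Why: LiN(SiMe3)2 removes the doubly activated C3–H of 6, the enolate carbon attacks the acid chloride to form C3–C4 and the second equivalent of base gives the enolate of 13; on heating in DMF the enolate oxygen on C2 attacks the fluorine-bearing C8a ortho to the new C4 ketone and fluoride leaves (addition–elimination through a Meisenheimer adduct), forming O1–C8a. The closest known reaction type is the one-pot C-acylation/intramolecular SNAr of ketone enolates with 2-fluorobenzoyl chlorides to give chromones and flavones. The pyranone is the only ring closed, in a six-membered mode by oxygen attack on an arene carbon (formally 6-exo-trig with respect to C8a=C8). No stereocentre is created, because the product is a flavone (C2=C3), an oxidation level chosen so that the strongly basic event needs no stereocontrol and can scramble nothing. The step needs C- over O-acylation (a lithium enolate in a toluene-rich medium, with excess enolate returning any enol ester to the diketonate), a single enolizable site (unit 2 is a chromone with no α-CH2) and a single leaving group whose carbon is meta to both benzyloxy groups and so not deactivated by them.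

**Step 9**
Reactants: 14 5,7-bis(benzyloxy)-3-[5,7-bis(benzyloxy)-4-oxo-4H-chromen-8-yl]-2-[4-(benzyloxy)phenyl]-4H-chromen-4-one; 15 (4-methoxyphenyl)boronic acid
Product: 16 5,7-bis(benzyloxy)-3-[(2S)-5,7-bis(benzyloxy)-2-(4-methoxyphenyl)-4-oxo-3,4-dihydro-2H-chromen-8-yl]-2-[4-(benzyloxy)phenyl]-4H-chromen-4-one
Conditions: Pd(OCOCF3)2 (10 mol%), (R)-t-BuPyOx (12 mol%), NH4PF6 (30 mol%), H2O (5 equiv), ClCH2CH2Cl, 60 °C
Reagents that add atoms: none
Why: Palladium-catalysed asymmetric conjugate addition of an arylboronic acid to a chromone (transmetalation, enantio-determining carbopalladation placing the aryl group at C2 of unit 2, protonolysis of the palladium enolate), in which the pyridine–oxazoline ligand sets (2S) and the tetrasubstituted flavone alkene of unit 1 should not react.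

**Step 10**
Reactants: 16 5,7-bis(benzyloxy)-3-[(2S)-5,7-bis(benzyloxy)-2-(4-methoxyphenyl)-4-oxo-3,4-dihydro-2H-chromen-8-yl]-2-[4-(benzyloxy)phenyl]-4H-chromen-4-one
Product: 18 (2R,3S)-5,7-bis(benzyloxy)-3-[(2S)-5,7-bis(benzyloxy)-2-(4-methoxyphenyl)-4-oxo-3,4-dihydro-2H-chromen-8-yl]-2-[4-(benzyloxy)phenyl]-2,3-dihydro-4H-chromen-4-one, via cis-flavanone 17 (not isolated)
Conditions: [Rh(cod)Cl]2 (2.5 mol%), (S,R)-ZhaoPhos or its antipode (5.5 mol%; see assumption), H2 (60 bar), CH2Cl2/i-PrOH, 50 °C; then TsOH·H2O (10 mol%), CH2Cl2, rt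
Reagents that add atoms: none
Why: Proposed new method: asymmetric hydrogenation of the tetrasubstituted C2=C3 bond of a 2,3-diarylchromone is not known, the closest known reaction type being rhodium/bisphosphine–thiourea-catalysed asymmetric hydrogenation of 2-substituted chromones and of tetrasubstituted α,β-unsaturated ketones; the thiourea N–H groups should bind the C4 carbonyl of unit 1 and hold the alkene on rhodium, hydride insertion then delivers H to C2 on the ligand-defined face (2R), syn addition gives cis-2,3 product 17, and acid-catalysed enolization of the C3–H (alpha to the ketone and benzylic) equilibrates it to the trans-diequatorial (3S) isomer without touching C2, while the ketone of unit 2 and the benzyl ethers are inert to this catalyst.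

**Step 11**
Reactants: 18 (2R,3S)-5,7-bis(benzyloxy)-3-[(2S)-5,7-bis(benzyloxy)-2-(4-methoxyphenyl)-4-oxo-3,4-dihydro-2H-chromen-8-yl]-2-[4-(benzyloxy)phenyl]-2,3-dihydro-4H-chromen-4-one
Product: 19 (2R,3S)-5,7-dihydroxy-3-[(2S)-5,7-dihydroxy-2-(4-methoxyphenyl)-4-oxo-3,4-dihydro-2H-chromen-8-yl]-2-(4-hydroxyphenyl)-2,3-dihydro-4H-chromen-4-one (CNP0140544.1)
Conditions: H2 (1 atm), Pd/C (10 wt%), EtOAc/MeOH, rt
Reagents that add atoms: none
Why: Hydrogenolysis of the five benzyl ethers under neutral conditions, which should leave the aryl methyl ether, both ketones and all three stereocentres untouched (no base, hence no retro-oxa-Michael ring opening).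

**Compound list**

1 | 1-[2,4-bis(benzyloxy)-6-hydroxyphenyl]ethan-1-one | CC(=O)c1c(O)cc(OCc2ccccc2)cc1OCc1ccccc1 | starting material
2 | 1-[4,6-bis(benzyloxy)-2-hydroxy-3-iodophenyl]ethan-1-one | CC(=O)c1c(O)c(I)c(OCc2ccccc2)cc1OCc1ccccc1 | intermediate
3 | (E)-1-[4,6-bis(benzyloxy)-2-hydroxy-3-iodophenyl]-3-(dimethylamino)prop-2-en-1-one | CN(C)/C=C/C(=O)c1c(O)c(I)c(OCc2ccccc2)cc1OCc1ccccc1 | intermediate (not isolated)
4 | 5,7-bis(benzyloxy)-8-iodo-4H-chromen-4-one | O=c1ccoc2c(I)c(OCc3ccccc3)cc(OCc3ccccc3)c12 | intermediate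
5 | 1-[4-(benzyloxy)phenyl]ethan-1-one | CC(=O)c1ccc(OCc2ccccc2)cc1 | starting material
6 | 5,7-bis(benzyloxy)-8-{2-[4-(benzyloxy)phenyl]-2-oxoethyl}-4H-chromen-4-one | O=C(Cc1c(OCc2ccccc2)cc(OCc2ccccc2)c2c(=O)ccoc12)c1ccc(OCc2ccccc2)cc1 | intermediate
7 | 5-fluorobenzene-1,3-diol | Oc1cc(O)cc(F)c1 | starting material
8 | 1,3-bis(benzyloxy)-5-fluorobenzene | Fc1cc(OCc2ccccc2)cc(OCc2ccccc2)c1 | intermediate
9 | N-{[2,4-bis(benzyloxy)-6-fluorophenyl]methylidene}-N-methylmethanaminium chloride | C[N+](C)=Cc1c(F)cc(OCc2ccccc2)cc1OCc1ccccc1.[Cl-] | intermediate (not isolated)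
10 | 2,4-bis(benzyloxy)-6-fluorobenzaldehyde | O=Cc1c(F)cc(OCc2ccccc2)cc1OCc1ccccc1 | intermediate
11 | 2,4-bis(benzyloxy)-6-fluorobenzoic acid | OC(=O)c1c(F)cc(OCc2ccccc2)cc1OCc1ccccc1 | intermediate
12 | 2,4-bis(benzyloxy)-6-fluorobenzoyl chloride | O=C(Cl)c1c(F)cc(OCc2ccccc2)cc1OCc1ccccc1 | intermediate
13 | 2-[5,7-bis(benzyloxy)-4-oxo-4H-chromen-8-yl]-1-[2,4-bis(benzyloxy)-6-fluorophenyl]-3-[4-(benzyloxy)phenyl]propane-1,3-dione (present as its lithium enolate) | O=C(c1ccc(OCc2ccccc2)cc1)C(C(=O)c1c(F)cc(OCc2ccccc2)cc1OCc1ccccc1)c1c(OCc2ccccc2)cc(OCc2ccccc2)c2c(=O)ccoc12 | intermediate (not isolated)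
14 | 5,7-bis(benzyloxy)-3-[5,7-bis(benzyloxy)-4-oxo-4H-chromen-8-yl]-2-[4-(benzyloxy)phenyl]-4H-chromen-4-one | O=c1c(-c2c(OCc3ccccc3)cc(OCc3ccccc3)c3c(=O)ccoc23)c(-c2ccc(OCc3ccccc3)cc2)oc2cc(OCc3ccccc3)cc(OCc3ccccc3)c12 | intermediate
15 | (4-methoxyphenyl)boronic acid | COc1ccc(B(O)O)cc1 | starting material
16 | 5,7-bis(benzyloxy)-3-[(2S)-5,7-bis(benzyloxy)-2-(4-methoxyphenyl)-4-oxo-3,4-dihydro-2H-chromen-8-yl]-2-[4-(benzyloxy)phenyl]-4H-chromen-4-one | COc1ccc([C@@H]2CC(=O)c3c(OCc4ccccc4)cc(OCc4ccccc4)c(-c4c(-c5ccc(OCc6ccccc6)cc5)oc5cc(OCc6ccccc6)cc(OCc6ccccc6)c5c4=O)c3O2)cc1 | intermediate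
17 | (2R,3R)-5,7-bis(benzyloxy)-3-[(2S)-5,7-bis(benzyloxy)-2-(4-methoxyphenyl)-4-oxo-3,4-dihydro-2H-chromen-8-yl]-2-[4-(benzyloxy)phenyl]-2,3-dihydro-4H-chromen-4-one (2,3-cis) | COc1ccc([C@@H]2CC(=O)c3c(OCc4ccccc4)cc(OCc4ccccc4)c([C@H]4C(=O)c5c(OCc6ccccc6)cc(OCc6ccccc6)cc5O[C@H]4c4ccc(OCc5ccccc5)cc4)c3O2)cc1 | intermediate (not isolated)
18 | (2R,3S)-5,7-bis(benzyloxy)-3-[(2S)-5,7-bis(benzyloxy)-2-(4-methoxyphenyl)-4-oxo-3,4-dihydro-2H-chromen-8-yl]-2-[4-(benzyloxy)phenyl]-2,3-dihydro-4H-chromen-4-one (2,3-trans) | COc1ccc([C@@H]2CC(=O)c3c(OCc4ccccc4)cc(OCc4ccccc4)c([C@@H]4C(=O)c5c(OCc6ccccc6)cc(OCc6ccccc6)cc5O[C@H]4c4ccc(OCc5ccccc5)cc4)c3O2)cc1 | intermediate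
19 | (2R,3S)-5,7-dihydroxy-3-[(2S)-5,7-dihydroxy-2-(4-methoxyphenyl)-4-oxo-3,4-dihydro-2H-chromen-8-yl]-2-(4-hydroxyphenyl)-2,3-dihydro-4H-chromen-4-one | COc1ccc([C@@H]2CC(=O)c3c(O)cc(O)c([C@@H]4C(=O)c5c(O)cc(O)cc5O[C@H]4c4ccc(O)cc4)c3O2)cc1 | target

**Count**

Total: 11 steps. Longest linear sequence: 8 steps (7 to 19 through steps 4, 5, 6, 7, 8, 9, 10, 11); the other branch (1 to 19) is 7 steps.

**Steps most likely to fail**

1. Step 10 (Proposed new method). The crowded tetrasubstituted alkene may fail to bind and insert at rhodium, or facial selectivity may be poor, in particular for the atropisomer whose own facial bias opposes the ligand. Fallback with known chemistry, setting out from 16: LiBH(s-Bu)3 (excess), THF, −78 °C should reduce the flavone alkene of unit 1 in the conjugate sense (as known for 3-arylchromones) and the ketone of unit 2 to the carbinol, giving after protonation the trans-flavanone carbinol F1 together with its (2S,3R) unit-1 epimer. Dess–Martin periodinane then restores the ketone of unit 2. Because C2 of unit 2 is fixed as S, the two products are diastereomers, and chromatography should separate 18 from the (2S,3R) diastereomer F2. The route is rejoined at 18.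

2. Step 8. The crowded enolate may be acylated on oxygen without return to the diketonate, fluoride displacement on the electron-rich ring may stall, or base may attack the chromone of unit 2. Fallback, setting out from 4 (with starting material 1) and forming the same flavone from the phenol side: the Pd2(dba)3/XPhos/K3PO4 α-arylation is run with acetophenone 1 (phenol carried as phenoxide) to give the 2'-hydroxydeoxybenzoin F3. Acylation with 4-(benzyloxy)benzoyl chloride in pyridine gives the aryl ester F4. A Baker–Venkataraman O-to-C acyl shift (LiN(SiMe3)2, THF, −20 °C) gives the phenolic beta-diketone F5. Cyclodehydration (TsOH·H2O, toluene, 80 °C) closes the pyranone, and the route is rejoined at 14.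

3. Step 9. Carbopalladation of the hindered, electron-rich chromone next to the bulky flavone may be slower than protodeboronation of the boronic acid. Fallback, setting out from 6, with the order of events changed: the same Pd(OCOCF3)2/(R)-t-BuPyOx arylation with 15 is run on the less hindered chromone 6 to give the flavanone deoxybenzoin F6. The pyranone of unit 1 is then built without strong base: soft enolization (MgBr2·OEt2, i-Pr2NEt, CH2Cl2, rt) and C-acylation with 12 give the fluoro beta-diketone F7. Mild fluoride displacement (K2CO3, MeCN, 50 °C) then closes the ring, and the route is rejoined at 16.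

**Further compounds**

F1 | step 10 | (2R,3S)-5,7-bis(benzyloxy)-3-[(2S)-5,7-bis(benzyloxy)-4-hydroxy-2-(4-methoxyphenyl)-3,4-dihydro-2H-chromen-8-yl]-2-[4-(benzyloxy)phenyl]-2,3-dihydro-4H-chromen-4-one (carbinol carbon of unit 2 in either configuration) | COc1ccc([C@@H]2CC(O)c3c(OCc4ccccc4)cc(OCc4ccccc4)c([C@@H]4C(=O)c5c(OCc6ccccc6)cc(OCc6ccccc6)cc5O[C@H]4c4ccc(OCc5ccccc5)cc4)c3O2)cc1
F2 | step 10 | (2S,3R)-5,7-bis(benzyloxy)-3-[(2S)-5,7-bis(benzyloxy)-2-(4-methoxyphenyl)-4-oxo-3,4-dihydro-2H-chromen-8-yl]-2-[4-(benzyloxy)phenyl]-2,3-dihydro-4H-chromen-4-one | COc1ccc([C@@H]2CC(=O)c3c(OCc4ccccc4)cc(OCc4ccccc4)c([C@H]4C(=O)c5c(OCc6ccccc6)cc(OCc6ccccc6)cc5O[C@@H]4c4ccc(OCc5ccccc5)cc4)c3O2)cc1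
F3 | step 8 | 1-[2,4-bis(benzyloxy)-6-hydroxyphenyl]-2-[5,7-bis(benzyloxy)-4-oxo-4H-chromen-8-yl]ethan-1-one | O=C(Cc1c(OCc2ccccc2)cc(OCc2ccccc2)c2c(=O)ccoc12)c1c(O)cc(OCc2ccccc2)cc1OCc1ccccc1
F4 | step 8 | 3,5-bis(benzyloxy)-2-{[5,7-bis(benzyloxy)-4-oxo-4H-chromen-8-yl]acetyl}phenyl 4-(benzyloxy)benzoate | O=C(Cc1c(OCc2ccccc2)cc(OCc2ccccc2)c2c(=O)ccoc12)c1c(OC(=O)c2ccc(OCc3ccccc3)cc2)cc(OCc2ccccc2)cc1OCc1ccccc1
F5 | step 8 | 2-[5,7-bis(benzyloxy)-4-oxo-4H-chromen-8-yl]-1-[2,4-bis(benzyloxy)-6-hydroxyphenyl]-3-[4-(benzyloxy)phenyl]propane-1,3-dione | O=C(c1ccc(OCc2ccccc2)cc1)C(C(=O)c1c(O)cc(OCc2ccccc2)cc1OCc1ccccc1)c1c(OCc2ccccc2)cc(OCc2ccccc2)c2c(=O)ccoc12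
F6 | step 9 | (2S)-5,7-bis(benzyloxy)-8-{2-[4-(benzyloxy)phenyl]-2-oxoethyl}-2-(4-methoxyphenyl)-2,3-dihydro-4H-chromen-4-one | COc1ccc([C@@H]2CC(=O)c3c(OCc4ccccc4)cc(OCc4ccccc4)c(CC(=O)c4ccc(OCc5ccccc5)cc4)c3O2)cc1
F7 | step 9 | 2-[(2S)-5,7-bis(benzyloxy)-2-(4-methoxyphenyl)-4-oxo-3,4-dihydro-2H-chromen-8-yl]-1-[2,4-bis(benzyloxy)-6-fluorophenyl]-3-[4-(benzyloxy)phenyl]propane-1,3-dione | COc1ccc([C@@H]2CC(=O)c3c(OCc4ccccc4)cc(OCc4ccccc4)c(C(C(=O)c4ccc(OCc5ccccc5)cc4)C(=O)c4c(F)cc(OCc5ccccc5)cc4OCc4ccccc4)c3O2)cc1
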